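**Plan**

1. Locants (cembrane-type, used throughout): C1 bears the isopropylidene group (C15), C2 = ketone, C3/C4 = epoxide (C4 bears CH3), C7=C8 (C8 bears CH3), C9 = carbinol, C10/C11 = CH2, C12 = acetoxy carbon (bears CH3 = C20), C13/C14 = CH2.
2. Retrosynthesis cuts, in order: C9–OH back to the C9 ketone; the ring bond C11–C12; the C12–OAc bond (terminal alkyne + AcOH); C1–C2 (vinyllithium + epoxy aldehyde); C9–C10 (vinyl Grignard + enal) and C1–C14 (Negishi).
3. Enabling feature: C12 carries CH3 and OAc, so it is the H-atom adduct of an isopropenyl-acetate-type enol ester. C11 is β to the C9 oxygen, so it is the terminus of a C9 vinyl ketone. The 14-membered carbocycle closes between these two atoms.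
4. Forward: geranyl acetate gives the C2–C11 epoxy aldehyde 8; the C12–C1 bromide 12 is joined to it at C1–C2; deprotection, oxidation and AcOH addition give the open-chain enol acetate 17; the ring is closed; C9 is reduced last.
5. Stereochemistry: C3/C4 from Sharpless epoxidation (L-(+)-DET); C7=C8 (E) from geranyl acetate; C12 formed in the ring closure, relayed from the epoxide through the ring conformation; C9 by (S)-CBS reduction.

Key step: step 13

Assumption: 1,1-dibromo-2-methylprop-1-ene and (4-bromobut-1-yn-1-yl)trimethylsilane are taken as purchasable. Compounds 4–7, 14 and 15 are carried as mixtures of epimers at carbinol carbons that are later oxidised to ketones.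

**Route**

Step 1
Reactants: 1 geranyl acetate
Product: 2 (2E,6E)-8-hydroxy-3,7-dimethylocta-2,6-dien-1-yl acetate
Conditions: SeO2 (cat.), t-BuOOH, salicylic acid (cat.), CH2Cl2, rt
Reagents that add atoms: tert-butyl hydroperoxide, CC(C)(C)OO (oxygen source, transferred by the selenium catalyst)
Why: Selenium dioxide allylic oxidation (ene reaction then [2,3]-shift) should attack the (E)-methyl group of the distal, more electron-rich trisubstituted olefin, since the proximal olefin is deactivated by the allylic acetate.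

Step 2
Reactants: 2 (2E,6E)-8-hydroxy-3,7-dimethylocta-2,6-dien-1-yl acetate
Product: 3 (2E,6E)-3,7-dimethyl-8-oxoocta-2,6-dien-1-yl acetate
Conditions: MnO2, CH2Cl2, rt
Reagents that add atoms: none
Why: Manganese dioxide oxidises the primary allylic alcohol to the enal without touching the ester or the olefin geometry.

Step 3
Reactants: 3 (2E,6E)-3,7-dimethyl-8-oxoocta-2,6-dien-1-yl acetate
Product: 4 (2E,6E)-8-hydroxy-3,7-dimethyldeca-2,6,9-trien-1-yl acetate (racemic at C8 of this chain, the future C9)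
Conditions: vinylmagnesium bromide, THF, −78 °C
Reagents that add atoms: vinylmagnesium bromide, C=C[Mg]Br
Why: Grignard 1,2-addition to the α-substituted enal is much faster at −78 °C than attack on the acetate, and the new carbinol centre is left racemic on purpose because it becomes the C9 ketone.

Step 4
Reactants: 4 (2E,6E)-8-hydroxy-3,7-dimethyldeca-2,6,9-trien-1-yl acetate
Product: 5 (2E,6E)-8-(tert-butyldimethylsilyloxy)-3,7-dimethyldeca-2,6,9-trien-1-yl acetate (racemic)
Conditions: TBSCl, imidazole, DMF, rt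
Reagents that add atoms: tert-butyldimethylsilyl chloride, CC(C)(C)[Si](C)(C)Cl
Why: Standard silylation masks the secondary bis-allylic alcohol so that only the primary allylic alcohol is free in the epoxidation.

Step 5
Reactants: 5 (2E,6E)-8-(tert-butyldimethylsilyloxy)-3,7-dimethyldeca-2,6,9-trien-1-yl acetate
Product: 6 (2E,6E)-8-(tert-butyldimethylsilyloxy)-3,7-dimethyldeca-2,6,9-trien-1-ol (racemic)
Conditions: K2CO3 (cat.), MeOH, 0 °C to rt
Reagents that add atoms: none
Why: Base-catalysed transesterification removes the primary acetate while the TBS ether is stable.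

Step 6
Reactants: 6 (2E,6E)-8-(tert-butyldimethylsilyloxy)-3,7-dimethyldeca-2,6,9-trien-1-ol
Product: 7 [(2S,3S)-3-[(3E)-5-(tert-butyldimethylsilyloxy)-4-methylhepta-3,6-dien-1-yl]-3-methyloxiran-2-yl]methanol (both epimers at the silyloxy carbon)
Conditions: Ti(OiPr)4 (cat.), L-(+)-diethyl tartrate (cat.), t-BuOOH, 4 Å MS, CH2Cl2, −20 °C
Reagents that add atoms: tert-butyl hydroperoxide, CC(C)(C)OO
Why: Sharpless asymmetric epoxidation of the geraniol-type (E)-allylic alcohol with L-(+)-tartrate delivers oxygen to the face that gives the (2S,3S)-epoxy alcohol (reagent control, sets C3 and C4), and the other olefins carry no free allylic hydroxyl and should not react.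

Step 7
Reactants: 7 [(2S,3S)-3-[(3E)-5-(tert-butyldimethylsilyloxy)-4-methylhepta-3,6-dien-1-yl]-3-methyloxiran-2-yl]methanol
Product: 8 (2R,3S)-3-[(3E)-5-(tert-butyldimethylsilyloxy)-4-methylhepta-3,6-dien-1-yl]-3-methyloxirane-2-carbaldehyde
Conditions: Dess–Martin periodinane, CH2Cl2, 0 °C to rt
Reagents that add atoms: none
Why: Dess–Martin oxidation gives the α,β-epoxy aldehyde under near-neutral conditions without epimerisation or epoxide opening.

Step 8
Reactants: 9 (4-bromobut-1-yn-1-yl)trimethylsilane, 10 1,1-dibromo-2-methylprop-1-ene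
Product: 12 (5-bromo-6-methylhept-5-en-1-yn-1-yl)trimethylsilane, via homopropargylic zinc bromide 11 (not isolated)
Conditions: Zn, LiCl, THF, 50 °C; then 10, Pd(DPEphos)Cl2 (cat.), THF, 0 °C to rt
Reagents that add atoms: none
Why: Negishi mono-alkylation of a 1,1-dibromoalkene; the two C–Br bonds of 10 are equivalent, and after the first coupling the remaining C–Br sits on a tetrasubstituted olefin and should undergo oxidative addition much more slowly.

Step 9
Reactants: 12 (5-bromo-6-methylhept-5-en-1-yn-1-yl)trimethylsilane, 8 (2R,3S)-3-[(3E)-5-(tert-butyldimethylsilyloxy)-4-methylhepta-3,6-dien-1-yl]-3-methyloxirane-2-carbaldehyde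
Product: 14 1-[(2S,3S)-3-[(3E)-5-(tert-butyldimethylsilyloxy)-4-methylhepta-3,6-dien-1-yl]-3-methyloxiran-2-yl]-2-(propan-2-ylidene)-6-(trimethylsilyl)hex-5-yn-1-ol (epimers at both carbinol carbons), via vinyllithium 13 (not isolated)
Conditions: t-BuLi (2 equiv per 12), Et2O, −78 °C; then 8, −78 °C; H2O quench
Reagents that add atoms: none
Why: Bromine–lithium exchange gives the tetrasubstituted vinyllithium, which adds 1,2 to the epoxy aldehyde at low temperature to form the C1–C2 bond; the silyl alkyne, silyl ether and epoxide tolerate it, and the C2 configuration is irrelevant because C2 is oxidised.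

Step 10
Reactants: 14 1-[(2S,3S)-3-[(3E)-5-(tert-butyldimethylsilyloxy)-4-methylhepta-3,6-dien-1-yl]-3-methyloxiran-2-yl]-2-(propan-2-ylidene)-6-(trimethylsilyl)hex-5-yn-1-ol
Product: 15 1-[(2S,3S)-3-[(3E)-5-hydroxy-4-methylhepta-3,6-dien-1-yl]-3-methyloxiran-2-yl]-2-(propan-2-ylidene)hex-5-yn-1-ol (epimers at both carbinol carbons)
Conditions: TBAF, AcOH, THF, 0 °C to rt
Reagents that add atoms: none
Why: Fluoride cleaves the alkynyl C–Si bond and the O–Si bond in one operation, and the acetic acid buffer suppresses epoxide migration in the epoxy alcohol.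

Step 11
Reactants: 15 1-[(2S,3S)-3-[(3E)-5-hydroxy-4-methylhepta-3,6-dien-1-yl]-3-methyloxiran-2-yl]-2-(propan-2-ylidene)hex-5-yn-1-ol
Product: 16 1-[(2R,3S)-3-methyl-3-[(3E)-4-methyl-5-oxohepta-3,6-dien-1-yl]oxiran-2-yl]-2-(propan-2-ylidene)hex-5-yn-1-one
Conditions: Dess–Martin periodinane (excess), CH2Cl2, 0 °C
Reagents that add atoms: none
Why: Dess–Martin oxidation converts both secondary allylic alcohols to the C2 epoxy enone and the C9 divinyl ketone, which removes both temporary stereocentres.

Step 12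
Reactants: 16 1-[(2R,3S)-3-methyl-3-[(3E)-4-methyl-5-oxohepta-3,6-dien-1-yl]oxiran-2-yl]-2-(propan-2-ylidene)hex-5-yn-1-one
Product: 17 6-methyl-5-{[(2R,3S)-3-methyl-3-[(3E)-4-methyl-5-oxohepta-3,6-dien-1-yl]oxiran-2-yl]carbonyl}hepta-1,5-dien-2-yl acetate
Conditions: AcOH, [RuCl2(p-cymene)]2 (cat.), P(2-furyl)3 (cat.), Na2CO3 (cat.), toluene, 50 °C
Reagents that add atoms: acetic acid, CC(=O)O
Why: Ruthenium-catalysed Markovnikov addition of a carboxylic acid to a terminal alkyne gives the 2-acetoxy-1-alkene; the reaction class tolerates α,β-unsaturated carbonyl groups, and the ketone-deactivated epoxide should resist the weak acid.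

Step 13
Reactants: 17 6-methyl-5-{[(2R,3S)-3-methyl-3-[(3E)-4-methyl-5-oxohepta-3,6-dien-1-yl]oxiran-2-yl]carbonyl}hepta-1,5-dien-2-yl acetate
Product: 18 (3R,4S,7E,12R)-12-acetoxy-3,4-epoxycembra-1(15),7-diene-2,9-dione
Conditions: Fe(acac)3, PhSiH3, EtOH/(CH2OH)2, 60 °C, syringe-pump addition of 17 (final concentration about 2 mM)
Reagents that add atoms: none
Why: Proposed new method: an iron hydride formed from Fe(III) and PhSiH3 should transfer a hydrogen atom to the terminal CH2 of the enol acetate (the only electron-rich olefin, the other three being conjugated to C=O), which creates the C20 methyl group and a tertiary α-acetoxy radical at C12; this nucleophilic radical adds to the unsubstituted β-carbon C11 of the vinyl ketone, and the α-keto radical at C10 is reduced by Fe(II) and protonated by ethanol. The closest known reactions are the intermolecular iron-hydride reductive coupling of oxygen-substituted olefins with enones and the tin-hydride radical macrocyclisation of ω-halo vinyl ketones to 14-membered rings; the combination as a hydrogen-atom-transfer macrocyclisation from an enol ester has not been shown. The ring closes in the 14-endo-trig mode, preferred over 13-exo because it leads to the stabilised α-keto radical and over attack at C7 or C15 because those β-carbons are substituted. C12 is the only new stereocentre and has no local controller: its configuration must be relayed from the (3R,4S)-epoxide through the folded transition state defined by the rigid epoxy enone and (E)-dienone units, and any 12-epimer is a diastereomer that is removed by chromatography. The step needs slow addition so that cyclisation outruns intermolecular addition, and a low standing hydride concentration so that it outruns reduction of the radical or of the vinyl ketone. Because the acetate is already on C12 when the C9 ketone appears, no free γ-hydroxy ketone can form a hemiketal.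

Step 14
Reactants: 18 (3R,4S,7E,12R)-12-acetoxy-3,4-epoxycembra-1(15),7-diene-2,9-dione
Product: 19 (3R,4S,7E,9R,12R)-12-acetoxy-3,4-epoxy-9-hydroxycembra-1(15),7-dien-2-one (CNP0404804.1)
Conditions: (S)-2-methyl-CBS-oxazaborolidine, catecholborane, toluene, −78 °C
Reagents that add atoms: none
Why: In the Corey–Bakshi–Shibata reduction the (S)-catalyst binds the C9 carbonyl anti to the larger α-methylalkenyl group (C8) and delivers hydride to the face that gives (9R), while the C2 ketone, flanked by the tetrasubstituted C1 and the epoxide carbon C3, should be too hindered to bind.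

**Compound list**

1 | geranyl acetate, (2E)-3,7-dimethylocta-2,6-dien-1-yl acetate | CC(=O)OC/C=C(\C)CCC=C(C)C | starting material
2 | (2E,6E)-8-hydroxy-3,7-dimethylocta-2,6-dien-1-yl acetate | CC(=O)OC/C=C(\C)CC/C=C(\C)CO | intermediate
3 | (2E,6E)-3,7-dimethyl-8-oxoocta-2,6-dien-1-yl acetate | CC(=O)OC/C=C(\C)CC/C=C(\C)C=O | intermediate
4 | (2E,6E)-8-hydroxy-3,7-dimethyldeca-2,6,9-trien-1-yl acetate (racemic) | CC(=O)OC/C=C(\C)CC/C=C(\C)C(O)C=C | intermediate
5 | (2E,6E)-8-(tert-butyldimethylsilyloxy)-3,7-dimethyldeca-2,6,9-trien-1-yl acetate (racemic) | CC(=O)OC/C=C(\C)CC/C=C(\C)C(O[Si](C)(C)C(C)(C)C)C=C | intermediate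
6 | (2E,6E)-8-(tert-butyldimethylsilyloxy)-3,7-dimethyldeca-2,6,9-trien-1-ol (racemic) | OC/C=C(\C)CC/C=C(\C)C(O[Si](C)(C)C(C)(C)C)C=C | intermediate
7 | [(2S,3S)-3-[(3E)-5-(tert-butyldimethylsilyloxy)-4-methylhepta-3,6-dien-1-yl]-3-methyloxiran-2-yl]methanol (epimers at the silyloxy carbon) | OC[C@@H]1O[C@@]1(C)CC/C=C(\C)C(O[Si](C)(C)C(C)(C)C)C=C | intermediate
8 | (2R,3S)-3-[(3E)-5-(tert-butyldimethylsilyloxy)-4-methylhepta-3,6-dien-1-yl]-3-methyloxirane-2-carbaldehyde (epimers at the silyloxy carbon) | O=C[C@@H]1O[C@@]1(C)CC/C=C(\C)C(O[Si](C)(C)C(C)(C)C)C=C | intermediate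
9 | (4-bromobut-1-yn-1-yl)trimethylsilane | C[Si](C)(C)C#CCCBr | starting material
10 | 1,1-dibromo-2-methylprop-1-ene | CC(C)=C(Br)Br | starting material
11 | [4-(trimethylsilyl)but-3-yn-1-yl]zinc bromide | C[Si](C)(C)C#CCC[Zn]Br | intermediate
12 | (5-bromo-6-methylhept-5-en-1-yn-1-yl)trimethylsilane | CC(C)=C(Br)CCC#C[Si](C)(C)C | intermediate
13 | [2-methyl-7-(trimethylsilyl)hept-2-en-6-yn-3-yl]lithium | CC(C)=C([Li])CCC#C[Si](C)(C)C | intermediate
14 | 1-[(2S,3S)-3-[(3E)-5-(tert-butyldimethylsilyloxy)-4-methylhepta-3,6-dien-1-yl]-3-methyloxiran-2-yl]-2-(propan-2-ylidene)-6-(trimethylsilyl)hex-5-yn-1-ol (epimers at both carbinol carbons) | CC(C)=C(CCC#C[Si](C)(C)C)C(O)[C@@H]1O[C@@]1(C)CC/C=C(\C)C(O[Si](C)(C)C(C)(C)C)C=C | intermediate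
15 | 1-[(2S,3S)-3-[(3E)-5-hydroxy-4-methylhepta-3,6-dien-1-yl]-3-methyloxiran-2-yl]-2-(propan-2-ylidene)hex-5-yn-1-ol (epimers at both carbinol carbons) | C#CCCC(=C(C)C)C(O)[C@@H]1O[C@@]1(C)CC/C=C(\C)C(O)C=C | intermediate
16 | 1-[(2R,3S)-3-methyl-3-[(3E)-4-methyl-5-oxohepta-3,6-dien-1-yl]oxiran-2-yl]-2-(propan-2-ylidene)hex-5-yn-1-one | C#CCCC(=C(C)C)C(=O)[C@@H]1O[C@@]1(C)CC/C=C(\C)C(=O)C=C | intermediate
17 | 6-methyl-5-{[(2R,3S)-3-methyl-3-[(3E)-4-methyl-5-oxohepta-3,6-dien-1-yl]oxiran-2-yl]carbonyl}hepta-1,5-dien-2-yl acetate | CC(=O)OC(=C)CCC(=C(C)C)C(=O)[C@@H]1O[C@@]1(C)CC/C=C(\C)C(=O)C=C | intermediate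
18 | (3R,4S,7E,12R)-12-acetoxy-3,4-epoxycembra-1(15),7-diene-2,9-dione | CC(=O)O[C@]1(C)CCC(=C(C)C)C(=O)[C@@H]2O[C@@]2(C)CC/C=C(\C)C(=O)CC1 | intermediate
19 | (3R,4S,7E,9R,12R)-12-acetoxy-3,4-epoxy-9-hydroxycembra-1(15),7-dien-2-one | CC(=O)O[C@]1(C)CCC(=C(C)C)C(=O)[C@@H]2O[C@@]2(C)CC/C=C(\C)[C@H](O)CC1 | target

**Totals**

Total step count: 14. Longest linear sequence: 13 steps (steps 1–7 and 9–14, from geranyl acetate); step 8 is the side branch.

**Three steps most likely to fail**

Step 13 (labelled step; radical macrocyclisation). What may go wrong: oligomerisation instead of ring closure; reduction of the C12 radical or conjugate reduction of the vinyl ketone before cyclisation; and poor facial selectivity at C12, which has only remote control. The fallback uses known chemistry, sets out from 15 and comes back at 18. The same C11–C12 bond is closed by a ruthenium-catalysed alkene–alkyne coupling, a reaction class with macrocyclisation precedent. Diol 15 ([CpRu(MeCN)3]PF6 cat., acetone, rt, high dilution) joins the internal alkyne carbon C12 to the terminal carbon C11 of the C9 allylic alcohol unit. β-Hydride elimination of the carbinol hydrogen then leads through the enol to the macrocyclic ketone with an exocyclic methylene at C12, (3S,4S,7E)-3,4-epoxy-2-hydroxycembra-1(15),7,12(20)-trien-9-one F1 (C2 epimers). Dess–Martin oxidation gives (3R,4S,7E)-3,4-epoxycembra-1(15),7,12(20)-triene-2,9-dione F2. Mukaiyama hydration (Co(acac)2, PhSiH3, O2, i-PrOH) of the only non-conjugated olefin gives the tertiary alcohol (3R,4S,7E,12R)-3,4-epoxy-12-hydroxycembra-1(15),7-diene-2,9-dione F3, with C12 now set on the preformed ring by peripheral oxygen capture. Acetylation (Ac2O, DMAP, Et3N) returns to 18.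

Step 12 (alkyne hydroacetoxylation). What may go wrong: conjugate addition or polymerisation at the vinyl ketone under the warm, weakly basic conditions, or loss of Markovnikov selectivity. The fallback sets out from 14 and comes back at 17; it forms the enol acetate before the vinyl ketone exists. Dess–Martin oxidation of 14 gives 1-[(2R,3S)-3-[(3E)-5-(tert-butyldimethylsilyloxy)-4-methylhepta-3,6-dien-1-yl]-3-methyloxiran-2-yl]-2-(propan-2-ylidene)-6-(trimethylsilyl)hex-5-yn-1-one F4. K2CO3 in MeOH removes the alkynyl silyl group to give the terminal alkyne 1-[(2R,3S)-3-[(3E)-5-(tert-butyldimethylsilyloxy)-4-methylhepta-3,6-dien-1-yl]-3-methyloxiran-2-yl]-2-(propan-2-ylidene)hex-5-yn-1-one F5. The same ruthenium-catalysed AcOH addition gives 5-{[(2R,3S)-3-[(3E)-5-(tert-butyldimethylsilyloxy)-4-methylhepta-3,6-dien-1-yl]-3-methyloxiran-2-yl]carbonyl}-6-methylhepta-1,5-dien-2-yl acetate F6. HF·pyridine frees the bis-allylic alcohol 5-{[(2R,3S)-3-[(3E)-5-hydroxy-4-methylhepta-3,6-dien-1-yl]-3-methyloxiran-2-yl]carbonyl}-6-methylhepta-1,5-dien-2-yl acetate F7. Dess–Martin oxidation then gives 17 immediately before the ring closure.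

Step 14 (CBS reduction). What may go wrong: the ring conformation may override the catalyst and give the wrong face at C9, or the C2 ketone may be reduced as well. The fallback sets out from 18 and comes back at 19; it switches from reagent control to substrate control followed by inversion. Luche reduction (NaBH4, CeCl3·7H2O, MeOH, −78 °C) reduces the less hindered C9 enone 1,2 from the ring-preferred face. If this gives the (9S) alcohol (3R,4S,7E,9S,12R)-12-acetoxy-3,4-epoxy-9-hydroxycembra-1(15),7-dien-2-one F8, Mitsunobu inversion (4-nitrobenzoic acid, PPh3, DIAD, THF, 0 °C) gives the (9R) ester (3R,4S,7E,9R,12R)-12-acetoxy-3,4-epoxy-9-(4-nitrobenzoyloxy)cembra-1(15),7-dien-2-one F9. Brief methanolysis (K2CO3, MeOH, 0 °C) cleaves the activated secondary ester faster than the tertiary acetate and gives 19.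

**Further compounds**

F1 | step 13 | (3S,4S,7E)-3,4-epoxy-2-hydroxycembra-1(15),7,12(20)-trien-9-one (C2 epimers) | C=C1CCC(=C(C)C)C(O)[C@@H]2O[C@@]2(C)CC/C=C(\C)C(=O)CC1
F2 | step 13 | (3R,4S,7E)-3,4-epoxycembra-1(15),7,12(20)-triene-2,9-dione | C=C1CCC(=C(C)C)C(=O)[C@@H]2O[C@@]2(C)CC/C=C(\C)C(=O)CC1
F3 | step 13 | (3R,4S,7E,12R)-3,4-epoxy-12-hydroxycembra-1(15),7-diene-2,9-dione | O[C@]1(C)CCC(=C(C)C)C(=O)[C@@H]2O[C@@]2(C)CC/C=C(\C)C(=O)CC1
F4 | step 12 | 1-[(2R,3S)-3-[(3E)-5-(tert-butyldimethylsilyloxy)-4-methylhepta-3,6-dien-1-yl]-3-methyloxiran-2-yl]-2-(propan-2-ylidene)-6-(trimethylsilyl)hex-5-yn-1-one | C[Si](C)(C)C#CCCC(=C(C)C)C(=O)[C@@H]1O[C@@]1(C)CC/C=C(\C)C(O[Si](C)(C)C(C)(C)C)C=C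
F5 | step 12 | 1-[(2R,3S)-3-[(3E)-5-(tert-butyldimethylsilyloxy)-4-methylhepta-3,6-dien-1-yl]-3-methyloxiran-2-yl]-2-(propan-2-ylidene)hex-5-yn-1-one | C#CCCC(=C(C)C)C(=O)[C@@H]1O[C@@]1(C)CC/C=C(\C)C(O[Si](C)(C)C(C)(C)C)C=C
F6 | step 12 | 5-{[(2R,3S)-3-[(3E)-5-(tert-butyldimethylsilyloxy)-4-methylhepta-3,6-dien-1-yl]-3-methyloxiran-2-yl]carbonyl}-6-methylhepta-1,5-dien-2-yl acetate | CC(=O)OC(=C)CCC(=C(C)C)C(=O)[C@@H]1O[C@@]1(C)CC/C=C(\C)C(O[Si](C)(C)C(C)(C)C)C=C
F7 | step 12 | 5-{[(2R,3S)-3-[(3E)-5-hydroxy-4-methylhepta-3,6-dien-1-yl]-3-methyloxiran-2-yl]carbonyl}-6-methylhepta-1,5-dien-2-yl acetate | CC(=O)OC(=C)CCC(=C(C)C)C(=O)[C@@H]1O[C@@]1(C)CC/C=C(\C)C(O)C=C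
F8 | step 14 | (3R,4S,7E,9S,12R)-12-acetoxy-3,4-epoxy-9-hydroxycembra-1(15),7-dien-2-one | CC(=O)O[C@]1(C)CCC(=C(C)C)C(=O)[C@@H]2O[C@@]2(C)CC/C=C(\C)[C@@H](O)CC1
F9 | step 14 | (3R,4S,7E,9R,12R)-12-acetoxy-3,4-epoxy-9-(4-nitrobenzoyloxy)cembra-1(15),7-dien-2-one | CC(=O)O[C@]1(C)CCC(=C(C)C)C(=O)[C@@H]2O[C@@]2(C)CC/C=C(\C)[C@H](OC(=O)c3ccc(cc3)[N+](=O)[O-])CC1
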